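**Retrosynthetic overview**

1. Target 27 is a melampolide. Ring A is the ten-membered carbocycle C1–C10 (C1=C10 ring-cis and carrying the C14 methyl ester, C4=C5 trans). Ring B is the α-methylene-γ-butyrolactone fused at C6–C7. O8 carries a methacrylate and C9 a free hydroxyl.
2. Feature used: C14 sits on C10, and the path C10–C9–C8–O8 places it two carbons from O8. C14 is therefore delivered as CO from O8 onto a C10≡C1 alkyne, closing a temporary five-membered lactone (ring T: O8–C14–C10–C9–C8) that fixes the C1=C10 geometry and tells O8 from O9.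
3. Ring T is then opened to the C14 methyl ester and a free O8, which is methacrylated. Rings A and B are closed last and together by CrCl2 allylation of a C6 enal by a C13 allylic bromide (bond C6–C7), followed by desilylation of O9.
4. The alkyne comes from a geraniol-derived enyne (C10, C1–C6, C15) and an (S)-glycerate Weinreb amide (C7–C9). C9 is set by asymmetric transfer hydrogenation of the ynone.
5. Order of ring formation: ring T (step 11, opened in step 12), then ring A and ring B in one operation (step 19).

Key step: step 11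

Remarks on the chemistry:
- Germacrane numbering is used for every intermediate (C11–C13 lactone side chain, C14 ester carbon on C10, C15 methyl on C4).
- Assumption: the facial sense of the transfer hydrogenation in step 7 follows the usual model in which the alkynyl group takes the place of the aryl group of an aryl ketone; this calls for the (R,R)-configured catalyst to give (9S).
- The CIP label of C8 changes from S to R in aldehyde 20 only because C7 gains priority; the spatial arrangement is unchanged.

**Route**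

Step 1
Reactants: 1 geraniol
Product: 2 geranyl 4-methoxybenzyl ether
Conditions: NaH, PMBCl, Bu4NI (cat.), THF/DMF, 0 °C → rt
Reagents that add atoms: 4-methoxybenzyl chloride, COc1ccc(CCl)cc1
Why: Williamson etherification of the primary allylic alkoxide with a benzylic chloride under iodide catalysis; the (E)-olefin that becomes C4=C5 is untouched.

Step 2
Reactants: 2 geranyl 4-methoxybenzyl ether
Product: 3 6,7-epoxygeranyl 4-methoxybenzyl ether (racemic at the epoxide carbon)
Conditions: mCPBA (1.05 equiv), CH2Cl2, −20 → 0 °C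
Reagents that add atoms: 3-chloroperoxybenzoic acid, OOC(=O)c1cccc(Cl)c1
Why: Prilezhaev epoxidation should be faster at the remote, more electron-rich trisubstituted olefin than at the olefin deactivated inductively by the allylic ether oxygen; the new stereocentre is cleaved in the next step.

Step 3
Reactants: 3 6,7-epoxygeranyl 4-methoxybenzyl ether
Product: 5 (4E)-6-[(4-methoxybenzyl)oxy]-4-methylhex-4-enal, via 6,7-diol 4 (not isolated)
Conditions: H5IO6 (1.2 equiv), THF/H2O, 0 °C
Reagents that add atoms: none
Why: Acid-mediated hydration of the epoxide at its tertiary carbon followed by Malaprade glycol cleavage with periodic acid should release acetone and leave the aldehyde carbon (C1), whose oxygen is the former epoxide oxygen.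

Step 4
Reactants: 5 (4E)-6-[(4-methoxybenzyl)oxy]-4-methylhex-4-enal; 6 dimethyl (1-diazo-2-oxopropyl)phosphonate
Product: 7 (E)-enyne 1-methoxy-4-({[(2E)-3-methylhept-2-en-6-yn-1-yl]oxy}methyl)benzene
Conditions: K2CO3 (2 equiv), MeOH, 0 °C → rt
Reagents that add atoms: dimethyl (1-diazo-2-oxopropyl)phosphonate (compound 6), COP(=O)(OC)C(=[N+]=[N-])C(C)=O
Why: Seyferth–Gilbert homologation in its Ohira–Bestmann form: methanolysis of 6 gives the diazomethylphosphonate anion, which adds to the aldehyde, eliminates dimethyl phosphate and loses N2 with 1,2-hydrogen shift to give the terminal alkyne (C10) under conditions mild enough for an enolisable aldehyde.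

Step 5
Reactants: 8 methyl (S)-2,2-dimethyl-1,3-dioxolane-4-carboxylate
Product: 9 (4S)-N-methoxy-N,2,2-trimethyl-1,3-dioxolane-4-carboxamide
Conditions: MeNH(OMe)·HCl (1.5 equiv), i-PrMgCl (3 equiv), THF, −20 °C
Reagents that add atoms: N,O-dimethylhydroxylamine hydrochloride, CNOC.Cl
Why: Weinreb amidation of the ester by the chloromagnesium amide at low temperature should not epimerise the α-alkoxy stereocentre (C8), and it avoids the configurationally fragile glyceraldehyde acetonide.

Step 6
Reactants: 7 (E)-enyne; 9 Weinreb amide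
Product: 10 (6E)-1-[(4S)-2,2-dimethyl-1,3-dioxolan-4-yl]-8-[(4-methoxybenzyl)oxy]-6-methyloct-6-en-2-yn-1-one
Conditions: 7, n-BuLi (1.05 equiv), THF, −78 °C; then 9, −78 → −20 °C; aq NH4Cl
Reagents that add atoms: none
Why: Weinreb ketone synthesis: the lithium acetylide adds once because the chelated tetrahedral intermediate persists until work-up, forming the C9–C10 bond without touching C8.

Step 7
Reactants: 10 ynone
Product: 11 (1S,6E)-1-[(4S)-2,2-dimethyl-1,3-dioxolan-4-yl]-8-[(4-methoxybenzyl)oxy]-6-methyloct-6-en-2-yn-1-ol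
Conditions: Ru[(R,R)-TsNCH(Ph)CH(Ph)NH](p-cymene) (2 mol %), i-PrOH, rt
Reagents that add atoms: none
Why: Noyori asymmetric transfer hydrogenation of an α,β-acetylenic ketone: the bifunctional ruthenium hydride–amine delivers hydride and proton through a six-membered transition state, so the catalyst and not the weak bias of C8 should set C9 as S (the 8,9-syn relationship), and the base-free medium should spare the α-alkoxy ketone from epimerisation.

Step 8
Reactants: 11 propargylic alcohol
Product: 12 C9 tert-butyldimethylsilyl ether of 11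
Conditions: TBSCl, imidazole, DMF, rt
Reagents that add atoms: tert-butyldimethylsilyl chloride, CC(C)(C)[Si](C)(C)Cl
Why: Imidazole-promoted silylation of the secondary propargylic alcohol blocks O9 for the whole route, in particular during the carbonylation.

Step 9
Reactants: 12 silyl ether acetonide
Product: 13 (2S,3S,8E)-3-[(tert-butyldimethylsilyl)oxy]-10-[(4-methoxybenzyl)oxy]-8-methyldec-8-en-4-yne-1,2-diol
Conditions: PPTS (0.2 equiv), MeOH, rt → 40 °C
Reagents that add atoms: none
Why: Acid-catalysed transacetalisation of the terminal acetonide to methanol under pyridinium buffering should be tolerated by the secondary TBS ether and the PMB ether.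

Step 10
Reactants: 13 diol
Product: 14 (2S,3S,8E)-3-[(tert-butyldimethylsilyl)oxy]-10-[(4-methoxybenzyl)oxy]-8-methyl-1-[(triethylsilyl)oxy]dec-8-en-4-yn-2-ol
Conditions: TESCl (1.05 equiv), imidazole, CH2Cl2, −40 °C
Reagents that add atoms: chlorotriethylsilane, CC[Si](Cl)(CC)CC
Why: Silylation at low temperature should take the primary O7 in preference to the secondary O8, which is flanked by the OTBS-bearing C9, leaving exactly the homopropargylic C8 hydroxyl free.

Step 11
Reactants: 14 homopropargylic alcohol; 15 carbon monoxide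
Product: 16 (3E,4S,5S)-4-[(tert-butyldimethylsilyl)oxy]-3-{(4E)-6-[(4-methoxybenzyl)oxy]-4-methylhex-4-en-1-ylidene}-5-{[(triethylsilyl)oxy]methyl}oxolan-2-one
Conditions: PdCl2 (5 mol %), SnCl2 (5 mol %), PPh3 (10 mol %), CO (8 atm), MeCN, 70 °C
Reagents that add atoms: carbon monoxide (compound 15), [C-]#[O+]
Why: On divalent palladium (PdCl2/PPh3 activated by SnCl2 as a trichlorostannate ligand) the free C8 hydroxyl attacks coordinated CO to give an alkoxycarbonylpalladium species (bond O8–C14) with release of HCl, the tethered C10≡C1 triple bond inserts syn into the Pd–C14 bond (bond C14–C10), and protonolysis of the C1–Pd bond with retention returns the catalyst without change of oxidation state. The closest known reaction type is the palladium-catalysed cyclocarbonylation of homopropargylic alcohols to α-methylene- and (E)-α-alkylidene-γ-butyrolactones. The five-membered ring O8–C14–C10–C9–C8 closes in the 5-exo-dig mode with respect to the alkyne. No stereocentre is formed and C8 and C9 are not touched; the new stereoelement is the C1=C10 geometry, fixed by syn acylpalladation and retentive protonolysis so that C14 and H1 are cis, which is the ring-cis arrangement of C2 and C9 required by the target. The step needs O8 alone to act as nucleophile and a five-membered ring: silylation of the propargylic O9 and of O7 (which would give the six-membered lactone) and the two-carbon spacing between O8 and C10 secure this. The isolated trisubstituted olefin and the PMB ether are not expected to compete for the catalyst.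

Step 12
Reactants: 16 temporary lactone
Product: 18 methyl (2E,6E)-2-[(1S,2S)-1-(TBS-oxy)-2-hydroxy-3-(TES-oxy)propyl]-8-(PMB-oxy)-6-methylocta-2,6-dienoate, via lithium hydroxy carboxylate 17 (not isolated)
Conditions: LiOH·H2O (1.2 equiv), THF/H2O (4:1), 0 °C; concentrate, toluene azeotrope; MeI (5 equiv), DMF, 0 °C → rt; extractive work-up, used at once
Reagents that add atoms: lithium hydroxide, [Li+].[OH-]; iodomethane, CI
Why: Saponification cleaves the acyl–O8 bond of the α-alkylidene lactone and the lithium carboxylate is O-methylated by SN2 reaction with MeI, so the free γ-hydroxy acid, which would close again, is never formed, and the neutral C8 hydroxyl is not alkylated.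

Step 13
Reactants: 18 hydroxy methyl ester
Product: 19 methyl (2E,6E)-2-[(1S,2S)-1-(TBS-oxy)-2-(methacryloyloxy)-3-(TES-oxy)propyl]-8-(PMB-oxy)-6-methylocta-2,6-dienoate
Conditions: methacrylic anhydride (3 equiv), Et3N, DMAP (0.3 equiv), CH2Cl2, 0 °C → rt
Reagents that add atoms: methacrylic anhydride, CC(=C)C(=O)OC(=O)C(C)=C
Why: DMAP-catalysed acyl transfer to the only free hydroxyl (O8, singled out by the temporary lactone) should outrun re-lactonisation onto C14 when run directly on crude 18.

Step 14
Reactants: 19 methacrylate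
Product: 20 methyl (2E,6E)-2-[(1S,2R)-1-(TBS-oxy)-2-(methacryloyloxy)-3-oxopropyl]-8-(PMB-oxy)-6-methylocta-2,6-dienoate
Conditions: (COCl)2, DMSO, CH2Cl2, −78 → −40 °C; then Et3N, −78 → −20 °C; cold pH 7 work-up
Reagents that add atoms: none
Why: Swern conditions convert a primary triethylsilyl ether directly into the aldehyde (the chlorodimethylsulfonium ion cleaves the primary Si–O bond to the alkoxysulfonium ion) while the secondary TBS ether is inert, so a free C7 alcohol that could take over the C8 acyl group or lactonise onto C14 is never released.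

Step 15
Reactants: 20 C7 aldehyde
Product: 21 Morita–Baylis–Hillman alcohol, methyl (2E,6E)-2-[(1S,2S,3RS)-1-(TBS-oxy)-3-hydroxy-4-(methoxycarbonyl)-2-(methacryloyloxy)pent-4-en-1-yl]-8-(PMB-oxy)-6-methylocta-2,6-dienoate
Conditions: methyl acrylate (20 equiv, neat), DABCO (1 equiv), rt
Reagents that add atoms: methyl acrylate, C=CC(=O)OC
Why: Morita–Baylis–Hillman reaction: the DABCO–acrylate zwitterionic enolate adds to the α-oxygenated, hence activated, aldehyde to form C7–C11, the α-substituted methacrylate and the trisubstituted enoate being inert as acceptors; the C7 configuration is immaterial because C7 becomes sp2 in step 16.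

Step 16
Reactants: 21 Morita–Baylis–Hillman alcohol
Product: 22 methyl (2E,6E)-2-[(1S,2S,3Z)-5-bromo-1-(TBS-oxy)-4-(methoxycarbonyl)-2-(methacryloyloxy)pent-3-en-1-yl]-8-(PMB-oxy)-6-methylocta-2,6-dienoate
Conditions: NBS, Me2S (premixed), CH2Cl2, 0 °C → rt
Reagents that add atoms: N-bromosuccinimide, BrN1C(=O)CCC1=O
Why: Corey–Kim-type activation of the allylic alcohol as its alkoxysulfonium ion and SN2' attack of bromide at C13 should give the conjugated (Z)-2-(bromomethyl)alk-2-enoate (C8 trans to C12), the usual outcome for such alcohols.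

Step 17
Reactants: 22 allylic bromide PMB ether
Product: 23 C6 allylic alcohol, methyl (2E,6E)-2-[(1S,2S,3Z)-5-bromo-1-(TBS-oxy)-4-(methoxycarbonyl)-2-(methacryloyloxy)pent-3-en-1-yl]-8-hydroxy-6-methylocta-2,6-dienoate
Conditions: DDQ (1.3 equiv), CH2Cl2/pH 7 buffer (10:1), 0 °C
Reagents that add atoms: none
Why: Oxidative PMB cleavage (hydride abstraction from the electron-rich benzylic position, hydrolysis of the oxocarbenium ion) should leave silyl ether, esters and allylic bromide untouched.

Step 18
Reactants: 23 C6 allylic alcohol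
Product: 24 C6 enal, methyl (2E,6E)-2-[(1S,2S,3Z)-5-bromo-1-(TBS-oxy)-4-(methoxycarbonyl)-2-(methacryloyloxy)pent-3-en-1-yl]-6-methyl-8-oxoocta-2,6-dienoate
Conditions: MnO2 (20 equiv), CH2Cl2, rt
Reagents that add atoms: none
Why: MnO2 oxidises allylic alcohols selectively and should give the (E)-enal without touching the allylic bromide.

Step 19
Reactants: 24 enal allylic bromide
Product: 26 C9 TBS ether of the target, via ten-membered C6 hydroxy diester 25 (not isolated)
Conditions: CrCl2 (8 equiv), THF, 2 mM (slow addition of 24), rt; aq NH4Cl; PPTS (cat.), CH2Cl2, rt to complete lactonisation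
Reagents that add atoms: none
Why: Intramolecular Nozaki–Hiyama-type allylation: CrCl2 inserts into the C13–Br bond and the allylchromium adds through its γ-carbon C7 to the C6 aldehyde in a six-membered cyclic transition state, closing ring A, after which the C6 alkoxide acylates on C12 (5-exo-trig) to close ring B; C6 (R) and C7 (S) are expected to arise under macrocyclic control, the ring-cis C1=C10 and trans C4=C5 olefins together with the C8 and C9 stereocentres favouring the transition state that places H6 and H7 anti (trans-fused lactone).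

Step 20
Reactants: 26 C9 TBS ether
Product: 27 target CNP0282644.1
Conditions: HF·pyridine, pyridine, THF, 0 °C → rt
Reagents that add atoms: none
Why: Fluoride-driven Si–O cleavage under buffered, mildly acidic conditions should free the C9 hydroxyl without acyl migration between O8 and O9, translactonisation or conjugate addition to the α-methylene lactone.

**Compound list**

1 | geraniol | CC(C)=CCC/C(C)=C/CO | starting material
2 | geranyl 4-methoxybenzyl ether | CC(C)=CCC/C(C)=C/COCc1ccc(OC)cc1 | intermediate
3 | 6,7-epoxygeranyl 4-methoxybenzyl ether (racemic epoxide) | CC1(C)OC1CC/C(C)=C/COCc1ccc(OC)cc1 | intermediate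
4 | (6E)-8-[(4-methoxybenzyl)oxy]-2,6-dimethyloct-6-ene-2,3-diol (racemic, not isolated) | CC(C)(O)C(O)CC/C(C)=C/COCc1ccc(OC)cc1 | intermediate
5 | (4E)-6-[(4-methoxybenzyl)oxy]-4-methylhex-4-enal | O=CCC/C(C)=C/COCc1ccc(OC)cc1 | intermediate
6 | dimethyl (1-diazo-2-oxopropyl)phosphonate | COP(=O)(OC)C(=[N+]=[N-])C(C)=O | starting material
7 | 1-methoxy-4-({[(2E)-3-methylhept-2-en-6-yn-1-yl]oxy}methyl)benzene | C#CCC/C(C)=C/COCc1ccc(OC)cc1 | intermediate
8 | methyl (S)-2,2-dimethyl-1,3-dioxolane-4-carboxylate | COC(=O)[C@@H]1COC(C)(C)O1 | starting material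
9 | (4S)-N-methoxy-N,2,2-trimethyl-1,3-dioxolane-4-carboxamide | CON(C)C(=O)[C@@H]1COC(C)(C)O1 | intermediate
10 | (6E)-1-[(4S)-2,2-dimethyl-1,3-dioxolan-4-yl]-8-[(4-methoxybenzyl)oxy]-6-methyloct-6-en-2-yn-1-one | O1[C@@H](COC1(C)C)C(=O)C#CCC/C(C)=C/COCc1ccc(OC)cc1 | intermediate
11 | (1S,6E)-1-[(4S)-2,2-dimethyl-1,3-dioxolan-4-yl]-8-[(4-methoxybenzyl)oxy]-6-methyloct-6-en-2-yn-1-ol | O1[C@@H](COC1(C)C)[C@@H](O)C#CCC/C(C)=C/COCc1ccc(OC)cc1 | intermediate
12 | C9 tert-butyldimethylsilyl ether of 11 (1S, 4S) | O1[C@@H](COC1(C)C)[C@@H](O[Si](C)(C)C(C)(C)C)C#CCC/C(C)=C/COCc1ccc(OC)cc1 | intermediate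
13 | (2S,3S,8E)-3-[(tert-butyldimethylsilyl)oxy]-10-[(4-methoxybenzyl)oxy]-8-methyldec-8-en-4-yne-1,2-diol | O[C@@H](CO)[C@@H](O[Si](C)(C)C(C)(C)C)C#CCC/C(C)=C/COCc1ccc(OC)cc1 | intermediate
14 | (2S,3S,8E)-3-[(tert-butyldimethylsilyl)oxy]-10-[(4-methoxybenzyl)oxy]-8-methyl-1-[(triethylsilyl)oxy]dec-8-en-4-yn-2-ol (key-step precursor; 8S,9S) | O[C@@H](CO[Si](CC)(CC)CC)[C@@H](O[Si](C)(C)C(C)(C)C)C#CCC/C(C)=C/COCc1ccc(OC)cc1 | intermediate
15 | carbon monoxide | [C-]#[O+] | starting material
16 | (3E,4S,5S)-4-[(tert-butyldimethylsilyl)oxy]-3-{(4E)-6-[(4-methoxybenzyl)oxy]-4-methylhex-4-en-1-ylidene}-5-{[(triethylsilyl)oxy]methyl}oxolan-2-one (key-step product, ring T) | O=C1O[C@@H](CO[Si](CC)(CC)CC)[C@@H](O[Si](C)(C)C(C)(C)C)/C1=C\CC/C(C)=C/COCc1ccc(OC)cc1 | intermediate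
17 | lithium (2E,6E)-2-[(1S,2S)-1-(TBS-oxy)-2-hydroxy-3-(TES-oxy)propyl]-8-(PMB-oxy)-6-methylocta-2,6-dienoate (not isolated) | O[C@@H](CO[Si](CC)(CC)CC)[C@@H](O[Si](C)(C)C(C)(C)C)/C(C(=O)[O-])=C\CC/C(C)=C/COCc1ccc(OC)cc1.[Li+] | intermediate
18 | methyl (2E,6E)-2-[(1S,2S)-1-(TBS-oxy)-2-hydroxy-3-(TES-oxy)propyl]-8-(PMB-oxy)-6-methylocta-2,6-dienoate | O[C@@H](CO[Si](CC)(CC)CC)[C@@H](O[Si](C)(C)C(C)(C)C)/C(C(=O)OC)=C\CC/C(C)=C/COCc1ccc(OC)cc1 | intermediate
19 | methyl (2E,6E)-2-[(1S,2S)-1-(TBS-oxy)-2-(methacryloyloxy)-3-(TES-oxy)propyl]-8-(PMB-oxy)-6-methylocta-2,6-dienoate | C=C(C)C(=O)O[C@@H](CO[Si](CC)(CC)CC)[C@@H](O[Si](C)(C)C(C)(C)C)/C(C(=O)OC)=C\CC/C(C)=C/COCc1ccc(OC)cc1 | intermediate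
20 | methyl (2E,6E)-2-[(1S,2R)-1-(TBS-oxy)-2-(methacryloyloxy)-3-oxopropyl]-8-(PMB-oxy)-6-methylocta-2,6-dienoate | C=C(C)C(=O)O[C@@H](C=O)[C@@H](O[Si](C)(C)C(C)(C)C)/C(C(=O)OC)=C\CC/C(C)=C/COCc1ccc(OC)cc1 | intermediate
21 | methyl (2E,6E)-2-[(1S,2S,3RS)-1-(TBS-oxy)-3-hydroxy-4-(methoxycarbonyl)-2-(methacryloyloxy)pent-4-en-1-yl]-8-(PMB-oxy)-6-methylocta-2,6-dienoate (C7 epimers) | C=C(C)C(=O)O[C@@H](C(O)C(=C)C(=O)OC)[C@@H](O[Si](C)(C)C(C)(C)C)/C(C(=O)OC)=C\CC/C(C)=C/COCc1ccc(OC)cc1 | intermediate
22 | methyl (2E,6E)-2-[(1S,2S,3Z)-5-bromo-1-(TBS-oxy)-4-(methoxycarbonyl)-2-(methacryloyloxy)pent-3-en-1-yl]-8-(PMB-oxy)-6-methylocta-2,6-dienoate | C=C(C)C(=O)O[C@@H](/C=C(/C(=O)OC)CBr)[C@@H](O[Si](C)(C)C(C)(C)C)/C(C(=O)OC)=C\CC/C(C)=C/COCc1ccc(OC)cc1 | intermediate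
23 | methyl (2E,6E)-2-[(1S,2S,3Z)-5-bromo-1-(TBS-oxy)-4-(methoxycarbonyl)-2-(methacryloyloxy)pent-3-en-1-yl]-8-hydroxy-6-methylocta-2,6-dienoate | C=C(C)C(=O)O[C@@H](/C=C(/C(=O)OC)CBr)[C@@H](O[Si](C)(C)C(C)(C)C)/C(C(=O)OC)=C\CC/C(C)=C/CO | intermediate
24 | methyl (2E,6E)-2-[(1S,2S,3Z)-5-bromo-1-(TBS-oxy)-4-(methoxycarbonyl)-2-(methacryloyloxy)pent-3-en-1-yl]-6-methyl-8-oxoocta-2,6-dienoate | C=C(C)C(=O)O[C@@H](/C=C(/C(=O)OC)CBr)[C@@H](O[Si](C)(C)C(C)(C)C)/C(C(=O)OC)=C\CC/C(C)=C/C=O | intermediate
25 | (6R,7S,8S,9S)-ten-membered hydroxy diester: ring A with C6 OH (chromium alkoxide before work-up), C7 1-(methoxycarbonyl)vinyl, C8 methacrylate, C9 OTBS, C10 CO2Me (not isolated) | C=C(C)C(=O)O[C@H]1[C@@H](C(=C)C(=O)OC)[C@H](O)/C=C(\C)CC/C=C(/C(=O)OC)[C@@H]1O[Si](C)(C)C(C)(C)C | intermediate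
26 | methyl (3aS,4S,5S,6E,10E,11aR)-5-[(tert-butyldimethylsilyl)oxy]-10-methyl-4-(methacryloyloxy)-3-methylidene-2-oxo-2,3,3a,4,5,8,9,11a-octahydrocyclodeca[b]furan-6-carboxylate | C=C(C)C(=O)O[C@H]1[C@H]2C(=C)C(=O)O[C@@H]2/C=C(\C)CC/C=C(/C(=O)OC)[C@@H]1O[Si](C)(C)C(C)(C)C | intermediate
27 | methyl (3aS,4S,5S,6E,10E,11aR)-5-hydroxy-10-methyl-4-(methacryloyloxy)-3-methylidene-2-oxo-2,3,3a,4,5,8,9,11a-octahydrocyclodeca[b]furan-6-carboxylate (CNP0282644.1; 6R,7S,8S,9S in germacrane numbering) | C=C(C)C(=O)O[C@H]1[C@H]2C(=C)C(=O)O[C@@H]2/C=C(\C)CC/C=C(/C(=O)OC)[C@@H]1O | target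

**Step count**

Total: 20 steps. Longest linear sequence: 19 steps (steps 1–4 and 6–20, from geraniol).

**Steps most likely to fail**

Step 19 (ring closure). Intermolecular coupling or simple reduction of the bromide may outrun the ten-membered ring closure. The allylchromium may lose the C8 acyloxy group by reductive 1,4-elimination. The facial course at C6/C7 may place the lactone cis or on the wrong face of ring A, since the stereochemical outcome rests on macrocyclic control alone.

Step 11 (cyclocarbonylation). Insertion of the disubstituted alkyne, flanked by the bulky C9 silyl ether, into the Pd–C14 bond may be slow. Catalyst decay, acid-induced loss or migration of the triethylsilyl group and hydration of the alkyne could then take over. Fallback, from 14 and returning at 16: the same lactone by carbonylation of a vinyl iodide.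
- PdCl2(PPh3)2-catalysed syn hydrostannation with Bu3SnH should place tin on C10 (next to the oxygenated C9) and hydrogen on C1, giving the (E)-C10 tributylstannyl alkene F1.
- I2 in CH2Cl2 at 0 °C would give, with retention, the (E)-C10 vinyl iodide F2.
- Pd(PPh3)4, CO (1 atm), Et3N, MeCN, 50 °C: oxidative addition to zerovalent palladium, CO insertion and acylation of the C8 hydroxyl should deliver 16 with the same C1=C10 geometry.

Step 15 (Morita–Baylis–Hillman reaction). The slow addition under amine base leaves time for enolisation of the α-acyloxy aldehyde. This could cause epimerisation at C8, β-elimination of the C9 silyloxy group towards a dienal, and 1,2-shift of the methacryloyl group from O8 to the new C7 hydroxyl. Fallback, from 20 and returning at 21: vinylalumination. [1-(Methoxycarbonyl)vinyl]diisobutylaluminium is made beforehand from methyl propiolate, DIBAL-H and N-methylmorpholine N-oxide in THF at 0 °C and added to 20 at −78 → 0 °C. The same alcohol 21 should form within minutes and without amine base, so no further compound F0 arises.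

**Further compounds**

F1 | step 11 | (E)-C10 tributylstannyl alkene | O[C@@H](CO[Si](CC)(CC)CC)[C@@H](O[Si](C)(C)C(C)(C)C)/C(=C\CC/C(C)=C/COCc1ccc(OC)cc1)[Sn](CCCC)(CCCC)CCCC
F2 | step 11 | (E)-C10 vinyl iodide | O[C@@H](CO[Si](CC)(CC)CC)[C@@H](O[Si](C)(C)C(C)(C)C)/C(I)=C\CC/C(C)=C/COCc1ccc(OC)cc1
F0 | step 15 | none | none
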